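A direct plan would join salicylaldehyde A1 and mandelate A2 by Mitsunobu etherification (O1–C2), adjust both carbonyl carbons to dialdehyde A3 and close ring C at C3–C4 by a carbene-catalysed benzoin reaction to ketol A4, then oxidise and deprotect. Its weakest steps would be:
- the Mitsunobu etherification: a hindered, chelated phenol would have to displace a secondary benzylic oxyphosphonium that ionises easily;
- the benzoin closure: its Breslow intermediate would carry the aryloxy group in the β position and could expel it, and the aldehyde is enolisable;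
- the hydride reduction and double reoxidation leading to A3: two steps that add no complexity.

**Strategy.** The chromone is cut at C8a–O1 and C4a–C4, the two bonds that tie ring A to ring C, and at O1–C2. Ring A enters as a 3,5-dioxygenated benzyne that inserts into the C–O bond of the ring B arylpropiolic acid; the resulting o-hydroxyaryl ynone closes ring C in the same flask. The feature exploited is that ring A has oxygen at C5 beside C4a but hydrogen at C8 beside C8a: this directs O1 to C8a and the acyl carbon C4 to C4a. C3 is then hydroxylated through its lithio derivative. No ether has to be made at a benzylic carbon, no carbene-catalysed closure is needed and no carbonyl group is reduced and reoxidised.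

Key step: step 7

Remark on the chemistry: ethoxymethyl ethers (from chloromethyl ethyl ether) protect the phenols. They are assumed to match methoxymethyl ethers in stability to base, fluoride and organolithium reagents and in cleavage by dilute acid.

**Ring A: aryne precursor**

Step 1
Reactants: 1 phloroglucinol (benzene-1,3,5-triol); 2 chloromethyl ethyl ether
Product: 3 3,5-bis(ethoxymethoxy)phenol
Conditions: EtOCH2Cl (2.0 equiv), iPr2NEt (2.2 equiv), DMF, 0 °C → rt
Reagents that add atoms: chloromethyl ethyl ether (2), CCOCCl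
Why: Williamson-type O-alkylation by the hard α-chloro ether goes at oxygen and not at the ring carbons, and with two equivalents the bis-ether is the main statistical product, to be separated from mono- and tris-ether by chromatography.

Step 2
Reactants: 3 3,5-bis(ethoxymethoxy)phenol; 4 N-bromosuccinimide
Product: 5 2-bromo-3,5-bis(ethoxymethoxy)phenol
Conditions: NBS (1.0 equiv), iPr2NH (10 mol%), CH2Cl2, −78 → −20 °C
Reagents that add atoms: N-bromosuccinimide (4), O=C1CCC(=O)N1Br
Why: Electrophilic aromatic bromination in which the N-bromoamine formed from the catalytic amine is held by a hydrogen bond to the phenolic OH and delivers bromine to one of the two equivalent ortho positions, while the para position is shielded by both acetal groups; one equivalent at low temperature limits double bromination.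

Step 3
Reactants: 5 2-bromo-3,5-bis(ethoxymethoxy)phenol; 6 hexamethyldisilazane; 7 trifluoromethanesulfonic anhydride
Product: 10 3,5-bis(ethoxymethoxy)-2-(trimethylsilyl)phenyl trifluoromethanesulfonate, via aryl trimethylsilyl ether 8 (not isolated), via lithium 2-silylphenoxide 9 (not isolated)
Conditions: (Me3Si)2NH, THF, 65 °C, then evaporation; n-BuLi (1.1 equiv), THF, −78 °C; Tf2O (1.2 equiv), −78 °C
Reagents that add atoms: hexamethyldisilazane (6), C[Si](C)(C)N[Si](C)(C)C; trifluoromethanesulfonic anhydride (7), O=S(=O)(OS(=O)(=O)C(F)(F)F)C(F)(F)F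
Why: O-Silylation, bromine–lithium exchange and 1,3 O→C silyl shift of the o-lithioaryl silyl ether (retro-Brook rearrangement, driven by the Li–O bond) should give phenoxide 9, which is triflated at oxygen; the acetal ethers tolerate all three operations.

**Ring B: arylpropiolic acid**

Step 4
Reactants: 11 4-iodophenol; 12 prenyl bromide (1-bromo-3-methylbut-2-ene)
Product: 13 4-iodo-2,6-bis(3-methylbut-2-en-1-yl)phenol
Conditions: NaH (2.2 equiv), prenyl bromide (2.2 equiv), toluene, 0 °C → rt
Reagents that add atoms: prenyl bromide (12), CC(C)=CCBr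
Why: In toluene the sodium phenoxide reacts as a tight aggregate whose oxygen is screened, so the allylic bromide is attacked by the two ortho carbons in turn (phenoxide ortho-C-alkylation) while the para position is held by iodine.

Step 5
Reactants: 13 4-iodo-2,6-bis(3-methylbut-2-en-1-yl)phenol; 2 chloromethyl ethyl ether
Product: 14 2-(ethoxymethoxy)-5-iodo-1,3-bis(3-methylbut-2-en-1-yl)benzene
Conditions: NaH, EtOCH2Cl, DMF, 0 °C → rt
Reagents that add atoms: chloromethyl ethyl ether (2), CCOCCl
Why: Williamson-type O-alkylation of the hindered sodium phenoxide by the small, very reactive chloromethyl ether, so that no phenoxide is present later to compete for the aryne.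

Step 6
Reactants: 14 2-(ethoxymethoxy)-5-iodo-1,3-bis(3-methylbut-2-en-1-yl)benzene; 15 propiolic acid
Product: 16 3-[4-(ethoxymethoxy)-3,5-bis(3-methylbut-2-en-1-yl)phenyl]prop-2-ynoic acid
Conditions: propiolic acid (1.5 equiv), Pd(PPh3)4 (5 mol%), DBU (2.5 equiv), DMSO, rt; cold aq NaHSO4 work-up (pH 3)
Reagents that add atoms: propiolic acid (15), C#CC(=O)O
Why: Copper-free Sonogashira coupling of the aryl iodide with the acetylenic C–H of propiolic acid (as its DBU carboxylate) at room temperature, below the temperature at which the alkynoic acid would decarboxylate; acetals and alkenes are inert.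

**Union and completion**

Step 7
Reactants: 10 3,5-bis(ethoxymethoxy)-2-(trimethylsilyl)phenyl trifluoromethanesulfonate; 16 3-[4-(ethoxymethoxy)-3,5-bis(3-methylbut-2-en-1-yl)phenyl]prop-2-ynoic acid
Product: 19 5,7-bis(ethoxymethoxy)-2-[4-(ethoxymethoxy)-3,5-bis(3-methylbut-2-en-1-yl)phenyl]-4H-chromen-4-one, via aryne 17 (not isolated), via 2-hydroxyaryl ynone 18 (not isolated)
Conditions: 10 (1.0 equiv), 16 (1.2 equiv), CsF (4 equiv), THF, 125 °C, sealed tube
Reagents that add atoms: none
Why: Fluoride removes the trimethylsilyl group of 10 and triflate leaves, which gives aryne 17, and the carboxylate of 16 adds through oxygen to the aryne carbon that lies away from the neighbouring acetal oxygen (the future C8a), because that terminus of the distorted triple bond is the more electrophilic and the aryl anion then develops at the carbon next to the inductively withdrawing oxygen (the future C4a). The aryl anion attacks the carbonyl carbon of the aryl ester just formed through a four-membered transition state, a 1,3 O→C acyl shift of the anionic Fries type, so that the phenoxide of ynone 18 results with O1 on C8a and C4 on C4a. The phenoxide adds to the β-carbon of the ynone, and protonation of the allenolate by the hydrogen fluoride formed from the acid gives flavone 19. The closest known reaction type is the fluoride-induced insertion of arynes into the C–O bond of carboxylic acids, which with 3-arylpropiolic acids is known to end in flavones. Ring C closes in the 6-endo-dig mode, preferred to 5-exo-dig closure (an aurone) because the ynone is polarised toward attack at its β-carbon, and no stereocentre is formed. The step needs the carboxylate to outrun an ene reaction of the aryne with the prenyl groups and the acyl shift to outrun protonation of the aryl anion, for which the anionic nucleophile in slight excess, the aprotic solvent and the high temperature are chosen; the second acetal oxygen (future C7) is meta to one terminus and para to the other and does not change the bias.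

Step 8
Reactants: 19 5,7-bis(ethoxymethoxy)-2-[4-(ethoxymethoxy)-3,5-bis(3-methylbut-2-en-1-yl)phenyl]-4H-chromen-4-one; 20 hydrogen peroxide
Product: 23 5,7-bis(ethoxymethoxy)-2-[4-(ethoxymethoxy)-3,5-bis(3-methylbut-2-en-1-yl)phenyl]-3-hydroxy-4H-chromen-4-one, via 3-lithioflavone 21 (not isolated), via flavon-3-ylboronate 22 (not isolated)
Conditions: LDA (1.3 equiv), THF, −78 °C; B(OMe)3 (2.5 equiv), −78 → 0 °C; AcOH, then 30% aq H2O2, 0 °C → rt
Reagents that add atoms: hydrogen peroxide (20), OO
Why: Amide-base lithiation at C3, the vinylic position next to the carbonyl group (a known reaction of flavones), borylation and oxidative 1,2-shift of the chromonyl group from boron to oxygen (boronate oxidation) should give the 3-hydroxy compound; peroxide under these conditions should not epoxidise the isolated prenyl double bonds as a dioxirane or peracid would.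

Step 9
Reactants: 23 5,7-bis(ethoxymethoxy)-2-[4-(ethoxymethoxy)-3,5-bis(3-methylbut-2-en-1-yl)phenyl]-3-hydroxy-4H-chromen-4-one
Product: 24 3,5,7-trihydroxy-2-[4-hydroxy-3,5-bis(3-methylbut-2-en-1-yl)phenyl]-4H-chromen-4-one (target)
Conditions: 3 M aq HCl, MeOH/THF, rt → 40 °C
Reagents that add atoms: none
Why: Acid-catalysed acetal exchange with methanol should remove the three ethoxymethyl groups as ethoxy(methoxy)methane under conditions mild enough to leave the prenyl double bonds beside the freed phenol unprotonated (acetal methanolysis).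

**Compound list**

1 | phloroglucinol (benzene-1,3,5-triol) | Oc1cc(O)cc(O)c1 | starting material
2 | chloromethyl ethyl ether | CCOCCl | starting material
3 | 3,5-bis(ethoxymethoxy)phenol | CCOCOc1cc(O)cc(OCOCC)c1 | intermediate
4 | N-bromosuccinimide | O=C1CCC(=O)N1Br | starting material
5 | 2-bromo-3,5-bis(ethoxymethoxy)phenol | CCOCOc1cc(O)c(Br)c(OCOCC)c1 | intermediate
6 | hexamethyldisilazane | C[Si](C)(C)N[Si](C)(C)C | starting material
7 | trifluoromethanesulfonic anhydride | O=S(=O)(OS(=O)(=O)C(F)(F)F)C(F)(F)F | starting material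
8 | [2-bromo-3,5-bis(ethoxymethoxy)phenoxy]trimethylsilane (not isolated) | CCOCOc1cc(O[Si](C)(C)C)c(Br)c(OCOCC)c1 | intermediate
9 | lithium 3,5-bis(ethoxymethoxy)-2-(trimethylsilyl)phenoxide (not isolated) | CCOCOc1cc(O[Li])c([Si](C)(C)C)c(OCOCC)c1 | intermediate
10 | 3,5-bis(ethoxymethoxy)-2-(trimethylsilyl)phenyl trifluoromethanesulfonate | CCOCOc1cc(OS(=O)(=O)C(F)(F)F)c([Si](C)(C)C)c(OCOCC)c1 | intermediate
11 | 4-iodophenol | Oc1ccc(I)cc1 | starting material
12 | prenyl bromide (1-bromo-3-methylbut-2-ene) | CC(C)=CCBr | starting material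
13 | 4-iodo-2,6-bis(3-methylbut-2-en-1-yl)phenol | CC(C)=CCc1cc(I)cc(CC=C(C)C)c1O | intermediate
14 | 2-(ethoxymethoxy)-5-iodo-1,3-bis(3-methylbut-2-en-1-yl)benzene | CC(C)=CCc1cc(I)cc(CC=C(C)C)c1OCOCC | intermediate
15 | propiolic acid | C#CC(=O)O | starting material
16 | 3-[4-(ethoxymethoxy)-3,5-bis(3-methylbut-2-en-1-yl)phenyl]prop-2-ynoic acid | CC(C)=CCc1cc(C#CC(=O)O)cc(CC=C(C)C)c1OCOCC | intermediate
17 | 3,5-bis(ethoxymethoxy)benzyne (1,2-didehydro-3,5-bis(ethoxymethoxy)benzene, not isolated) | CCOCOC1=CC(OCOCC)=CC#C1 | intermediate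
18 | 1-[2,4-bis(ethoxymethoxy)-6-hydroxyphenyl]-3-[4-(ethoxymethoxy)-3,5-bis(3-methylbut-2-en-1-yl)phenyl]prop-2-yn-1-one (as caesium phenoxide, not isolated) | CC(C)=CCc1cc(C#CC(=O)c2c(O)cc(OCOCC)cc2OCOCC)cc(CC=C(C)C)c1OCOCC | intermediate
19 | 5,7-bis(ethoxymethoxy)-2-[4-(ethoxymethoxy)-3,5-bis(3-methylbut-2-en-1-yl)phenyl]-4H-chromen-4-one | CC(C)=CCc1cc(-c2cc(=O)c3c(OCOCC)cc(OCOCC)cc3o2)cc(CC=C(C)C)c1OCOCC | intermediate
20 | hydrogen peroxide | OO | starting material
21 | 5,7-bis(ethoxymethoxy)-2-[4-(ethoxymethoxy)-3,5-bis(3-methylbut-2-en-1-yl)phenyl]-3-lithio-4H-chromen-4-one (not isolated) | CC(C)=CCc1cc(-c2oc3cc(OCOCC)cc(OCOCC)c3c(=O)c2[Li])cc(CC=C(C)C)c1OCOCC | intermediate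
22 | dimethyl {5,7-bis(ethoxymethoxy)-2-[4-(ethoxymethoxy)-3,5-bis(3-methylbut-2-en-1-yl)phenyl]-4-oxo-4H-chromen-3-yl}boronate (not isolated) | CC(C)=CCc1cc(-c2oc3cc(OCOCC)cc(OCOCC)c3c(=O)c2B(OC)OC)cc(CC=C(C)C)c1OCOCC | intermediate
23 | 5,7-bis(ethoxymethoxy)-2-[4-(ethoxymethoxy)-3,5-bis(3-methylbut-2-en-1-yl)phenyl]-3-hydroxy-4H-chromen-4-one | CC(C)=CCc1cc(-c2oc3cc(OCOCC)cc(OCOCC)c3c(=O)c2O)cc(CC=C(C)C)c1OCOCC | intermediate
24 | 3,5,7-trihydroxy-2-[4-hydroxy-3,5-bis(3-methylbut-2-en-1-yl)phenyl]-4H-chromen-4-one | CC(C)=CCc1cc(-c2oc3cc(O)cc(O)c3c(=O)c2O)cc(CC=C(C)C)c1O | target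

**Step count and risks**

Total step count: 9. Longest linear sequence: 6 steps (steps 1–3, then 7–9; the ring B branch, steps 4–6, then 7–9, is equally long).

Steps most likely to fail:

1. Step 7. The aryl anion may be protonated before the acyl shift (an aryl ester instead of the ketone), the propiolate may decarboxylate at 125 °C, or the aryne may be consumed by ene reaction with the prenyl groups. Fallback: a carbonylative annulation that builds the same ynone from an o-iodophenol, a terminal alkyne and carbon monoxide. It sets out from phenol 3 and acid 16. Iodination of 3 ortho to the hydroxyl (N-iodosuccinimide, cat. iPr2NH, CH2Cl2, −78 °C) would give 2-iodo-3,5-bis(ethoxymethoxy)phenol F1. Protodecarboxylation of 16 (CuCl cat., Et3N, MeCN, 60 °C) would give 5-ethynyl-2-(ethoxymethoxy)-1,3-bis(3-methylbut-2-en-1-yl)benzene F2. Carbonylative Sonogashira coupling of F1 with F2 (PdCl2(dppf) cat., Et2NH, CO 20 bar, 120 °C) would give ynone 18, which the amine should close to flavone 19, where the route is rejoined.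

2. Step 8. The base may deprotonate the benzylic–allylic methylene groups of ring B instead of C3, trapping by the borate may be incomplete, or the electron-rich product may be over-oxidised. Fallback: the C3 oxygen would come in with the acid partner, so that no C–H oxidation is needed. It sets out from iodide 14 and silyl triflate 10. Iodine–magnesium exchange on 14 (iPrMgCl·LiCl, THF, 0 °C) and carboxylation with CO2 would give 4-(ethoxymethoxy)-3,5-bis(3-methylbut-2-en-1-yl)benzoic acid F3. Alkylation with allyl bromoacetate (K2CO3, DMF) would give 2-oxo-2-(prop-2-en-1-yloxy)ethyl 4-(ethoxymethoxy)-3,5-bis(3-methylbut-2-en-1-yl)benzoate F4. Deallylation (Pd(PPh3)4 cat., morpholine, THF) would give 2-{[4-(ethoxymethoxy)-3,5-bis(3-methylbut-2-en-1-yl)benzoyl]oxy}acetic acid F5. The same aryne C–O insertion of F5 with 10 (CsF, THF, 125 °C) would give 2-[2,4-bis(ethoxymethoxy)-6-hydroxyphenyl]-2-oxoethyl 4-(ethoxymethoxy)-3,5-bis(3-methylbut-2-en-1-yl)benzoate F6. Base-mediated acyl migration to the 2-hydroxy-1,3-diketone and cyclodehydration (K2CO3, Bu4NBr, toluene, reflux), a known flavonol synthesis, would deliver 23, where the route is rejoined.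

3. Step 2. Bromine may enter para to the hydroxyl, between the two acetal oxygens, or twice. Fallback: directed ortho-metalation in place of electrophilic substitution. It sets out from phenol 3. Carbamoylation (Et2NCOCl, NaH, THF) would give 3,5-bis(ethoxymethoxy)phenyl N,N-diethylcarbamate F7. Lithiation between the carbamate and the acetal oxygen (s-BuLi, TMEDA, THF, −78 °C) with Me3SiCl quench would give 3,5-bis(ethoxymethoxy)-2-(trimethylsilyl)phenyl N,N-diethylcarbamate F8. Reductive cleavage (LiAlH4, THF, 0 °C → rt) would give 3,5-bis(ethoxymethoxy)-2-(trimethylsilyl)phenol F9. Deprotonation with n-BuLi at −78 °C would give lithium phenoxide 9, where the route is rejoined before the triflation of step 3.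

**Further compounds**

F1 | step 7 | 2-iodo-3,5-bis(ethoxymethoxy)phenol | CCOCOc1cc(O)c(I)c(OCOCC)c1
F2 | step 7 | 5-ethynyl-2-(ethoxymethoxy)-1,3-bis(3-methylbut-2-en-1-yl)benzene | CC(C)=CCc1cc(C#C)cc(CC=C(C)C)c1OCOCC
F3 | step 8 | 4-(ethoxymethoxy)-3,5-bis(3-methylbut-2-en-1-yl)benzoic acid | CC(C)=CCc1cc(C(=O)O)cc(CC=C(C)C)c1OCOCC
F4 | step 8 | 2-oxo-2-(prop-2-en-1-yloxy)ethyl 4-(ethoxymethoxy)-3,5-bis(3-methylbut-2-en-1-yl)benzoate | CC(C)=CCc1cc(C(=O)OCC(=O)OCC=C)cc(CC=C(C)C)c1OCOCC
F5 | step 8 | 2-{[4-(ethoxymethoxy)-3,5-bis(3-methylbut-2-en-1-yl)benzoyl]oxy}acetic acid | CC(C)=CCc1cc(C(=O)OCC(=O)O)cc(CC=C(C)C)c1OCOCC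
F6 | step 8 | 2-[2,4-bis(ethoxymethoxy)-6-hydroxyphenyl]-2-oxoethyl 4-(ethoxymethoxy)-3,5-bis(3-methylbut-2-en-1-yl)benzoate | CC(C)=CCc1cc(C(=O)OCC(=O)c2c(O)cc(OCOCC)cc2OCOCC)cc(CC=C(C)C)c1OCOCC
F7 | step 2 | 3,5-bis(ethoxymethoxy)phenyl N,N-diethylcarbamate | CCN(CC)C(=O)Oc1cc(OCOCC)cc(OCOCC)c1
F8 | step 2 | 3,5-bis(ethoxymethoxy)-2-(trimethylsilyl)phenyl N,N-diethylcarbamate | CCN(CC)C(=O)Oc1cc(OCOCC)cc(OCOCC)c1[Si](C)(C)C
F9 | step 2 | 3,5-bis(ethoxymethoxy)-2-(trimethylsilyl)phenol | CCOCOc1cc(O)c([Si](C)(C)C)c(OCOCC)c1
A1 | direct plan | 2-hydroxy-4,6-bis(methoxymethoxy)benzaldehyde | O=Cc1c(O)cc(OCOC)cc1OCOC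
A2 | direct plan | ethyl 2-hydroxy-2-[4-(methoxymethoxy)-3,5-bis(3-methylbut-2-en-1-yl)phenyl]acetate (racemic) | CCOC(=O)C(O)c1cc(CC=C(C)C)c(OCOC)c(CC=C(C)C)c1
A3 | direct plan | 2-[2-formyl-3,5-bis(methoxymethoxy)phenoxy]-2-[4-(methoxymethoxy)-3,5-bis(3-methylbut-2-en-1-yl)phenyl]acetaldehyde (racemic) | O=CC(Oc1cc(OCOC)cc(OCOC)c1C=O)c1cc(CC=C(C)C)c(OCOC)c(CC=C(C)C)c1
A4 | direct plan | 3-hydroxy-5,7-bis(methoxymethoxy)-2-[4-(methoxymethoxy)-3,5-bis(3-methylbut-2-en-1-yl)phenyl]chroman-4-one (racemic cis/trans mixture) | CC(C)=CCc1cc(C2Oc3cc(OCOC)cc(OCOC)c3C(=O)C2O)cc(CC=C(C)C)c1OCOC
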